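The C1'–C8' side chain is read as intact (E)-β-ocimene. The benzene ring sits on C1' and the acetoxy oxygen on C4', the two termini of the ocimene diene, with the C2'=C3' alkene between them. A single palladium-catalysed three-component coupling therefore joins ring carbon C3 to C1' and an acetate oxygen to C4', setting the E-alkene and the (R)-centre at C4' in one operation. Its precursors are (5-formyl-2-methoxyphenyl)boronic acid, (E)-β-ocimene and acetic acid, all commercial. The formyl group is a spectator that a closing Doebner condensation converts into the E-propenoic acid.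

Key step: step 1

Assumption: (E)-β-ocimene is bought as an E-enriched grade (fractionally distilled if needed) and used in excess; the side chain is numbered from the benzylic carbon C1' to C8', with methyl groups on C3' and C7', and C4' is (R) by CIP (O > C3' > C5' > H).

Step 1
Reactants: 1 (5-formyl-2-methoxyphenyl)boronic acid; 2 (E)-β-ocimene [(3E)-3,7-dimethylocta-1,3,6-triene]; 3 acetic acid
Product: 6 3-[(2E,4R)-4-acetoxy-3,7-dimethylocta-2,6-dien-1-yl]-4-methoxybenzaldehyde, via ArPd(OAc)(PyrOx) 4 (not isolated), via (η3-allyl)Pd(OAc)(PyrOx) 5 (not isolated)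
Conditions: Pd(OAc)2 (10 mol %), t-BuPyrOx [4-tert-butyl-2-(pyridin-2-yl)-4,5-dihydrooxazole] (12 mol %, as whichever enantiomer delivers (R)-6), 1,4-benzoquinone (2 equiv), LiOAc (0.5 equiv), AcOH (3, 10 equiv), 2 (3 equiv), 1,4-dioxane, 25 °C
Reagents that add atoms: none
Why: Proposed new method: boron-to-palladium transmetalation of 1 onto the ligand-bound divalent palladium acetate gives 4, which adds across the unsubstituted C1'=C2' vinyl terminus of the s-trans diene of 2 (Heck-type syn insertion, aryl to C1') and becomes the syn,syn-η3-allyl complex 5 over C2'–C4', whose C4' terminus is then attacked by acetate on the face opposite palladium while benzoquinone takes up the electrons and returns zerovalent palladium to the divalent state. The closest known reaction types are palladium-catalysed three-component couplings of an aryl donor, a 1,3-diene and a nucleophile through Heck insertion and η3-allyl capture, and the benzoquinone-mediated 1,4-diacetoxylation of 1,3-dienes with Pd(OAc)2; pairing an arylboronic acid with acetate capture on an acyclic trisubstituted diene has not been shown. No ring is closed; only the aryl–C1' bond and the C4'–O bond are formed. The C4' centre is controlled by the chiral pyridine–oxazoline ligand, which selects the diene face at insertion; palladium stays on that face of the allyl and acetate enters anti to it, so the configuration is relayed from the insertion event, and the ligand antipode that delivers (R) would be fixed in a first screen. The step needs 1,4- over 1,2-capture, E geometry at C2'=C3' and a single mode of acetate delivery: the syn position of C1' in the allyl, inherited from the s-trans diene, gives E, and the bidentate ligand leaves no site for inner-sphere acetate, but the preference for C4' over C2' is not secured by the substrate and rests on the ligand together with the bulk of the ortho-methoxybenzyl group at C2'. The trisubstituted C6'=C7' alkene is too hindered to insert, the aldehyde is inert, and excess benzoquinone keeps zerovalent palladium from re-ionising the product acetate.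

Step 2
Reactants: 6 3-[(2E,4R)-4-acetoxy-3,7-dimethylocta-2,6-dien-1-yl]-4-methoxybenzaldehyde; 7 malonic acid
Product: 9 (2E)-3-[3-[(2E,4R)-4-acetoxy-3,7-dimethylocta-2,6-dien-1-yl]-4-methoxyphenyl]prop-2-enoic acid, via arylidenemalonic acid 8 (not isolated)
Conditions: 7 (3 equiv), piperidine (0.1 equiv), pyridine, 85 °C
Reagents that add atoms: none
Why: Doebner modification of the Knoevenagel condensation: amine-catalysed condensation of the aryl aldehyde with malonic acid gives arylidenemalonic acid 8, which loses CO2 in hot pyridine to the thermodynamically preferred E-cinnamic acid, under weakly basic, non-hydrolytic conditions that should leave the secondary acetate, both trisubstituted alkenes and the C4' centre untouched.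

Compound list
1 | (5-formyl-2-methoxyphenyl)boronic acid | COc1ccc(C=O)cc1B(O)O | starting material
2 | (E)-β-ocimene, (3E)-3,7-dimethylocta-1,3,6-triene | C=C/C(C)=C/CC=C(C)C | starting material
3 | acetic acid | CC(=O)O | starting material
4 | ArPd(OAc)(PyrOx): (5-formyl-2-methoxyphenyl)palladium acetate bearing the pyridine–oxazoline ligand (ligand not drawn) | COc1ccc(C=O)cc1[Pd]OC(C)=O | intermediate
5 | (η3-allyl)Pd(OAc)(PyrOx): syn,syn-η3-allylpalladium acetate over C2'–C4' (drawn as its C2' σ-form, a transient carbon without fixed configuration; ligand not drawn) | COc1ccc(C=O)cc1CC([Pd]OC(C)=O)/C(C)=C/CC=C(C)C | intermediate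
6 | 3-[(2E,4R)-4-acetoxy-3,7-dimethylocta-2,6-dien-1-yl]-4-methoxybenzaldehyde | COc1ccc(C=O)cc1C/C=C(\C)[C@@H](CC=C(C)C)OC(C)=O | intermediate
7 | malonic acid | OC(=O)CC(=O)O | starting material
8 | 2-[[3-[(2E,4R)-4-acetoxy-3,7-dimethylocta-2,6-dien-1-yl]-4-methoxyphenyl]methylidene]propanedioic acid | COc1ccc(C=C(C(=O)O)C(=O)O)cc1C/C=C(\C)[C@@H](CC=C(C)C)OC(C)=O | intermediate
9 | (2E)-3-[3-[(2E,4R)-4-acetoxy-3,7-dimethylocta-2,6-dien-1-yl]-4-methoxyphenyl]prop-2-enoic acid | COc1ccc(/C=C/C(=O)O)cc1C/C=C(\C)[C@@H](CC=C(C)C)OC(C)=O | target

Total step count: 2. Longest linear sequence: 2.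

Steps most likely to fail (the route has only two steps, so both are listed, the labelled one first):

1. Step 1. Several processes may go wrong:
- acetate capture at C2' in place of C4' (1,2- instead of 1,4-addition);
- weak facial discrimination at the insertion, hence low enantiomeric purity;
- β-hydride loss from the allyl intermediate, giving a plain Heck triene;
- direct diacetoxylation of the diene without aryl transfer;
- homocoupling or protodeboronation of the boronic acid;
- palladium-mediated 1,3-transposition of the product acetate.

Fallback by known chemistry, setting out from 1 and returning to the route at 6. Commercial (E)-4-acetoxy-2-methylbut-2-enal (CC(=O)OC/C=C(\C)C=O) is allylated with allylboronic acid pinacol ester under chiral phosphoric acid catalysis ((R)-TRIP, (R)-3,3'-bis(2,4,6-triisopropylphenyl)-1,1'-binaphthyl-2,2'-diyl hydrogen phosphate, 5 mol %, toluene, −30 °C). Re-face allyl transfer is expected, and the antipodal acid would be taken if the sense proves opposite. This should give (2E,4R)-4-hydroxy-3-methylhepta-2,6-dien-1-yl acetate F1. A Suzuki–Miyaura-type allyl–aryl coupling of the primary allylic acetate of F1 with 1 (Pd(PPh3)4, KF, THF, 50 °C) should place the aryl group on the unsubstituted allyl terminus and give 3-[(2E,4R)-4-hydroxy-3-methylhepta-2,6-dien-1-yl]-4-methoxybenzaldehyde F2. The C4' oxygen is kept as a non-ionisable hydroxyl while zerovalent palladium is present. Acetylation (Ac2O, pyridine, DMAP, CH2Cl2, 0 °C to 25 °C) then gives (2E,4R)-1-(5-formyl-2-methoxyphenyl)-3-methylhepta-2,6-dien-4-yl acetate F3. Cross-metathesis of its terminal vinyl group with excess 2-methylbut-2-ene (second-generation Grubbs catalyst, CH2Cl2, 40 °C) converts allyl into prenyl, the trisubstituted C2'=C3' alkene staying inert, and delivers 6.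

2. Step 2. The allylic acetate may be lost by aminolysis or elimination in hot pyridine/piperidine, the electron-rich aldehyde may condense slowly, and decarboxylation may stay incomplete.

Fallback setting out from 6 and returning at 9. Horner–Wadsworth–Emmons olefination of 6 with triethyl phosphonoacetate (LiCl, DBU, MeCN, 25 °C) should give ethyl (2E)-3-[3-[(2E,4R)-4-acetoxy-3,7-dimethylocta-2,6-dien-1-yl]-4-methoxyphenyl]prop-2-enoate F4. Saponification of both esters (LiOH, THF/H2O, 25 °C) gives (2E)-3-[3-[(2E,4R)-4-hydroxy-3,7-dimethylocta-2,6-dien-1-yl]-4-methoxyphenyl]prop-2-enoic acid F5 without touching the C4' centre. O-Acetylation (Ac2O, pyridine, DMAP, then aqueous NaHCO3 to hydrolyse the mixed anhydride) restores the C4' acetate and gives 9.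

Further compounds
F1 | step 1 | (2E,4R)-4-hydroxy-3-methylhepta-2,6-dien-1-yl acetate | CC(=O)OC/C=C(\C)[C@@H](CC=C)O
F2 | step 1 | 3-[(2E,4R)-4-hydroxy-3-methylhepta-2,6-dien-1-yl]-4-methoxybenzaldehyde | COc1ccc(C=O)cc1C/C=C(\C)[C@@H](CC=C)O
F3 | step 1 | (2E,4R)-1-(5-formyl-2-methoxyphenyl)-3-methylhepta-2,6-dien-4-yl acetate | COc1ccc(C=O)cc1C/C=C(\C)[C@@H](CC=C)OC(C)=O
F4 | step 2 | ethyl (2E)-3-[3-[(2E,4R)-4-acetoxy-3,7-dimethylocta-2,6-dien-1-yl]-4-methoxyphenyl]prop-2-enoate | COc1ccc(/C=C/C(=O)OCC)cc1C/C=C(\C)[C@@H](CC=C(C)C)OC(C)=O
F5 | step 2 | (2E)-3-[3-[(2E,4R)-4-hydroxy-3,7-dimethylocta-2,6-dien-1-yl]-4-methoxyphenyl]prop-2-enoic acid | COc1ccc(/C=C/C(=O)O)cc1C/C=C(\C)[C@@H](CC=C(C)C)O
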